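Readings and results were generated by integration with made-up constants; noise was put on by code.

- 3 questions stand here: 2 reaction orders and what the amber run keeps at 84 min. Build one rule for the last.

| flask | substrate | coupling partner | catalyst | time |
|---|---|---|---|---|
| grey | 300 mM | 330 mM | 6.00 mM |  |
| teal | 600 mM | 330 mM | 6.00 mM |  |
| red | 300 mM | 330 mM | 18.0 mM |  |
| blue | 300 mM | 490 mM | 6.00 mM |  |
| amber | 120 mM | 150 mM | 6.00 mM | 84 min |

- grey run (time / min: [substrate] / mM): 3.4: 271.2; 5.7: 238.4; 9.8: 196.6; 17: 158.0; 29: 121.4; 49: 95.8; 84: 84.1
- teal run (time / min: [substrate] / mM): 3.4: 539.2; 5.7: 486.7; 9.8: 427.2; 17: 375.8; 29: 339.7; 49: 327.7; 84: 323.8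
- red run (time / min: [substrate] / mM): 3.4: 218.9; 5.7: 169.5; 9.8: 121.2; 17: 76.0; 29: 56.1; 49: 43.3; 84: 33.1
- blue run (time / min: [substrate] / mM): 3.4: 241.6; 5.7: 205.9; 9.8: 151.6; 17: 105.6; 29: 70.5; 49: 42.4; 84: 28.0

(readings scatter by 2 mM)

- Overall: substrate + coupling partner -> target, with catalyst as catalyst.
- Constant volume, constant temperature.
- An order is taken over about fifteen percent of the charge, up and down.

- reaction order in [coupling partner] at the outset, round the charge of the grey run, defined at two percent of the substrate turned into target
- reaction order in [catalyst] at the outset, round the charge of the grey run, defined at two percent of the substrate turned into target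
- substrate in the amber run at 84 min, as a share of the substrate charged

- Set the grey run beside the teal run: same partner and catalyst charges, but 2.00 times the substrate.
- Count partner in each. By the last reading, the grey run has put 0.654 of its partner charge into target and the teal run 0.837, so the teal run makes better use of the same charge.
- Note the grey run's paradox. Substrate is its limiting reagent on paper, with partner at 1.10 of the substrate charge, yet 0.280 of the substrate remains. Assume, then, that partner also disappears by a side route.
- Compare the two rates at one moment. Assume that, at fixed catalyst, coupling draws partner in proportion to partner and substrate, while loss draws it in proportion to partner alone.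
- Integrate that comparison into a budget, with every amount a share of the flask's substrate charge: partner charge = substrate turned + break-even level × ln(1 / share left).
- Treat the reading at 84 min as the end of the budget, as if no partner stood left there, although the grey run still drifts; the amber question sits at that same time. As shares of the grey charge, the grey run reads 0.299 and the teal run 0.291.
- Take their mean, a reading of 0.295, as the break-even substrate at a catalyst charge of 6.00 mM, the level at which coupling and loss draw partner equally fast.
- Now read the two endings on this assumption. The teal run's last reading stands at 1.08 of the grey charge, above break-even, so in the teal run coupling still outruns loss at that reading. The grey run's last reading has come down level with it, so in the grey run the two draw about equally at that reading.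
- Carry this to the amber run, which has the same catalyst charge. Its partner charge is 1.25 of its substrate, and break-even is 0.737 of that smaller charge.
- Solve the budget by Newton steps from 0.5: 0.403, then 40.9% of the substrate left. That is my figure.
- The forecast gives 1 in partner, 0.8 in catalyst and 43% left, arguing that “Stalling at less than full consumption of partner suggests the partner also decays”. Its amber figure stands above mine.
- The flask gives 1.0 in partner, 0.61 in catalyst and 43.9% left.

    active catalyst + substrate + coupling partner → target + active catalyst (36.36 M⁻² min⁻¹)
    coupling partner → lost reagent (0.01614 min⁻¹)
    catalyst + coupling partner → active catalyst + coupling partner (1.590 M⁻¹ min⁻¹)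

- The catalyst order lies below the forecast's, and the red run, with 3.00 times the catalyst, goes at 1.9 times the grey rate where both have made the same amount of target. The amber result lies above my figure. Put that result into the budget: it books 93.4% of the amber partner charge. Put in the blue run's last reading, with break-even at 0.295 of its charge, and it books 98.3% of the blue partner charge.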